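**Retrosynthetic overview**
- The tertiary (E)-cinnamate is cut to a tertiary acrylate plus iodobenzene (Heck). The acrylate comes from the 1,4-diol, whose C(Me)–O centre comes from methyl addition to the ring A ketone next to the ring fusion.
- The ring B alkene and the trans ring fusion come from deconjugative protonation of a conjugated bicyclic enone. The secondary alcohol comes from borohydride reduction of the ketone next to the angular methyl.
- The bicyclic ene-dione comes from a monocyclic 4-hydroxy-4-methylcyclohexenone carrying a formylalkyl chain. An acid-triggered 1,2-methyl shift from the carbinol carbon to the adjacent enone β-carbon creates the angular-methyl quaternary centre and the 1,4-dione, and the enol it releases closes ring B by aldol condensation.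
- That chain is attached by a vinylogous Michael union of (S)-4-hydroxy-3,4-dimethylcyclohex-2-enone with 2-isopropylacrolein (new C–C bond at the ring methyl).
- Ring A is bought as 2-methylcyclohexenone (asymmetric methyl addition, then allylic oxidation); ring B is formed second, in the rearrangement step.

Assumption: the SMILES is read as 1β-OH, 4β-cinnamoyloxy, 4α-Me, 5α-H, 10β-Me on a trans-decalin (eudesmane numbering 1R,4S,5R,10R), and 3-methyl-2-methylidenebutanal is taken as a catalogue compound.

**Step 1**
Reactants: 1 2-methylcyclohex-2-en-1-one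
Product: 2 (1S)-1,2-dimethylcyclohex-2-en-1-ol
Conditions: Me2Zn (3 equiv), Ti(OiPr)4 (1.2 equiv), trans-cyclohexane-1,2-diamine bis(10-camphorsulfonamide) diol ligand (10 mol %, antipode that gives the S alcohol), toluene–hexane, 23 °C; aq. NH4Cl
Reagents that add atoms: dimethylzinc, C[Zn]C
Why: Catalytic enantioselective 1,2-addition of a dialkylzinc to an α-substituted cyclic enone (titanium/bis(sulfonamide) diol catalysis), in which the catalyst distinguishes the sp2 methyl-bearing flank from the CH2 flank and sets the (S)-tertiary carbinol that later relays its configuration to the angular-methyl carbon.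

**Step 2**
Reactants: 2 (1S)-1,2-dimethylcyclohex-2-en-1-ol
Product: 3 (4S)-4-hydroxy-3,4-dimethylcyclohex-2-en-1-one
Conditions: Rh2(cap)4 (dirhodium tetracaprolactamate, 1 mol %), t-BuOOH (70% aq., 5 equiv), K2CO3 (0.5 equiv), CH2Cl2, 23 °C
Reagents that add atoms: tert-butyl hydroperoxide, CC(C)(C)OO
Why: Dirhodium-caprolactamate/hydroperoxide allylic C–H oxidation turns the only secondary allylic CH2 into the enone carbonyl (the other ring allylic position is the quaternary carbinol carbon) under basic, non-ionising conditions that leave the tertiary allylic alcohol and its configuration untouched.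

**Step 3**
Reactants: 3 (4S)-4-hydroxy-3,4-dimethylcyclohex-2-en-1-one; 4 3-methyl-2-methylidenebutanal
Product: 5 4-[(6S)-6-hydroxy-6-methyl-3-oxocyclohex-1-en-1-yl]-2-(propan-2-yl)butanal (both C2 epimers)
Conditions: 9-amino-9-deoxy-epi-quinine (20 mol %), 2-fluorobenzoic acid (40 mol %), 4 (2 equiv, slow addition), toluene, 40 °C
Reagents that add atoms: none
Why: Proposed new method: a primary amine condenses with the hindered enone 3 and, because the ring γ′-carbon is quaternary, only the ring methyl can be deprotonated to the linear exocyclic dienamine, whose terminal CH2 adds to the unhindered β-CH2 of the acid-activated α-branched enal 4 (vinylogous Michael addition that joins the two fragments, creates no lasting stereocentre and leaves the carbinol centre untouched); the closest known reaction type is the primary-amine dienamine-mediated γ-selective vinylogous Michael addition of 3-methylcyclohex-2-enones to nitroalkenes, which has not been shown for α-branched acroleins or for donors bearing a free γ′-tertiary hydroxyl.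

**Step 4**
Reactants: 5 4-[(6S)-6-hydroxy-6-methyl-3-oxocyclohex-1-en-1-yl]-2-(propan-2-yl)butanal
Product: 8 (4aR)-4a-methyl-7-(propan-2-yl)-2,3,4a,5,6,7-hexahydronaphthalene-1,4-dione (both C7 epimers), via rearranged diketo aldehyde 6 (not isolated), via bicyclic aldol 7 (not isolated)
Conditions: TfOH (20 mol %), ClCH2CH2Cl, 0 → 60 °C
Reagents that add atoms: none
Why: Protonation of the enone makes its β-carbon cationic, the pseudo-axial methyl on the adjacent carbinol carbon migrates to it suprafacially (vinylogous α-ketol, i.e. semipinacol-type 1,2-methyl shift as in the p-quinol to ene-dione rearrangement) so that the (S)-carbinol becomes the (R)-quaternary centre and a 1,4-dione, and the enol released at the former α-carbon closes ring B onto the aldehyde by acid-catalysed intramolecular aldol condensation.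

**Step 5**
Reactants: 8 (4aR)-4a-methyl-7-(propan-2-yl)-2,3,4a,5,6,7-hexahydronaphthalene-1,4-dione
Product: 9 (4R,4aR)-4-hydroxy-4a-methyl-7-(propan-2-yl)-3,4,4a,5,6,7-hexahydronaphthalen-1(2H)-one (both C7 epimers)
Conditions: NaBH4 (0.3 equiv), EtOH, −15 °C
Reagents that add atoms: none
Why: Chemoselective borohydride reduction in which, as in Wieland–Miescher-type diones, the saturated ketone next to the quaternary carbon reacts faster than the conjugated enone and hydride enters anti to the angular methyl, giving the alcohol cis to that methyl (4R).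

**Step 6**
Reactants: 9 (4R,4aR)-4-hydroxy-4a-methyl-7-(propan-2-yl)-3,4,4a,5,6,7-hexahydronaphthalen-1(2H)-one
Product: 10 (4R,4aR,8aR)-4-hydroxy-4a-methyl-7-(propan-2-yl)-3,4,4a,5,6,8a-hexahydronaphthalen-1(2H)-one
Conditions: KOtBu (5 equiv), t-BuOH–THF, 23 °C, 1 h; then poured into 10% aq. AcOH, 0 °C
Reagents that add atoms: none
Why: Deconjugation through the thermodynamic extended dienolate and kinetic α-protonation, where γ-deprotonation at the isopropyl-bearing carbon (the only γ-site, which also erases the epimer mixture) gives the linear dienolate and fast axial protonation at the ring-fusion carbon anti to the angular methyl gives the β,γ-enone with the trans ring fusion (8aR).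

**Step 7**
Reactants: 10 (4R,4aR,8aR)-4-hydroxy-4a-methyl-7-(propan-2-yl)-3,4,4a,5,6,8a-hexahydronaphthalen-1(2H)-one
Product: 11 (1S,4R,4aR,8aR)-1,4a-dimethyl-7-(propan-2-yl)-1,2,3,4,4a,5,6,8a-octahydronaphthalene-1,4-diol
Conditions: MeLi (4 equiv), CeCl3 (4 equiv), THF, −78 °C; aq. NH4Cl
Reagents that add atoms: methyllithium, [Li]C
Why: Organocerium 1,2-addition avoids enolisation of the β,γ-unsaturated ketone, and the methyl enters by equatorial attack from the face opposite the angular methyl because axial attack is blocked by the 1,3-diaxial methyl, giving the axial tertiary alcohol (1S).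

**Step 8**
Reactants: 11 (1S,4R,4aR,8aR)-1,4a-dimethyl-7-(propan-2-yl)-1,2,3,4,4a,5,6,8a-octahydronaphthalene-1,4-diol; 12 prop-2-enoyl chloride
Product: 15 (1S,4R,4aR,8aR)-4-hydroxy-1,4a-dimethyl-7-(propan-2-yl)-1,2,3,4,4a,5,6,8a-octahydronaphthalen-1-yl prop-2-enoate, via secondary trimethylsilyl ether 13 (not isolated), via silylated acrylate 14 (not isolated)
Conditions: n-BuLi (2.1 equiv), THF, −78 °C; Me3SiCl (1.05 equiv); then 12 (1.5 equiv), −78 → 0 °C; citric acid, MeOH–H2O, 23 °C
Reagents that add atoms: none
Why: The secondary lithium alkoxide is silylated much faster than the axial tertiary one flanked by the angular methyl, so only the tertiary alkoxide is O-acylated by the acid chloride (alkoxide acylation, no stereocentre touched) and the labile trimethylsilyl ether is cleaved in the acidic work-up.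

**Step 9**
Reactants: 15 (1S,4R,4aR,8aR)-4-hydroxy-1,4a-dimethyl-7-(propan-2-yl)-1,2,3,4,4a,5,6,8a-octahydronaphthalen-1-yl prop-2-enoate; 16 iodobenzene
Product: 17 (1S,4R,4aR,8aR)-4-hydroxy-1,4a-dimethyl-7-(propan-2-yl)-1,2,3,4,4a,5,6,8a-octahydronaphthalen-1-yl (2E)-3-phenylprop-2-enoate
Conditions: Pd(OAc)2 (5 mol %), P(o-tol)3 (10 mol %), Et3N (2 equiv), MeCN, 80 °C
Reagents that add atoms: none
Why: Mizoroki–Heck arylation of the acrylate, in which syn carbopalladation and syn β-hydride elimination give the (E)-cinnamate while the trisubstituted ring alkene, the free secondary alcohol and the tertiary ester do not react.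

**Compound list**
1 | 2-methylcyclohex-2-en-1-one | CC1=CCCCC1=O | starting material
2 | (1S)-1,2-dimethylcyclohex-2-en-1-ol | C1C=C(C)[C@@](C)(O)CC1 | intermediate
3 | (4S)-4-hydroxy-3,4-dimethylcyclohex-2-en-1-one | O=C1C=C(C)[C@@](C)(O)CC1 | intermediate
4 | 3-methyl-2-methylidenebutanal (2-isopropylacrolein) | CC(C)C(=C)C=O | starting material
5 | 4-[(6S)-6-hydroxy-6-methyl-3-oxocyclohex-1-en-1-yl]-2-(propan-2-yl)butanal (both C2 epimers) | O=C1C=C(CCC(C(C)C)C=O)[C@@](C)(O)CC1 | intermediate
6 | 4-[(1R)-1-methyl-2,5-dioxocyclohexyl]-2-(propan-2-yl)butanal | O=CC(C(C)C)CC[C@]1(C)CC(=O)CCC1=O | intermediate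
7 | (4aR)-8-hydroxy-4a-methyl-7-(propan-2-yl)octahydronaphthalene-1,4-dione | CC(C)C1CC[C@@]2(C)C(=O)CCC(=O)C2C1O | intermediate
8 | (4aR)-4a-methyl-7-(propan-2-yl)-2,3,4a,5,6,7-hexahydronaphthalene-1,4-dione (both C7 epimers) | CC(C)C1CC[C@@]2(C)C(=O)CCC(=O)C2=C1 | intermediate
9 | (4R,4aR)-4-hydroxy-4a-methyl-7-(propan-2-yl)-3,4,4a,5,6,7-hexahydronaphthalen-1(2H)-one (both C7 epimers) | CC(C)C1CC[C@@]2(C)[C@H](O)CCC(=O)C2=C1 | intermediate
10 | (4R,4aR,8aR)-4-hydroxy-4a-methyl-7-(propan-2-yl)-3,4,4a,5,6,8a-hexahydronaphthalen-1(2H)-one | CC(C)C1=C[C@@H]2[C@@](C)(CC1)[C@H](O)CCC2=O | intermediate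
11 | (1S,4R,4aR,8aR)-1,4a-dimethyl-7-(propan-2-yl)-1,2,3,4,4a,5,6,8a-octahydronaphthalene-1,4-diol | CC(C)C1=C[C@@H]2[C@@](C)(CC1)[C@H](O)CC[C@]2(C)O | intermediate
12 | prop-2-enoyl chloride (acryloyl chloride) | C=CC(Cl)=O | starting material
13 | (1S,4R,4aR,8aR)-1,4a-dimethyl-7-(propan-2-yl)-4-[(trimethylsilyl)oxy]-1,2,3,4,4a,5,6,8a-octahydronaphthalen-1-ol (present as its lithium alkoxide) | CC(C)C1=C[C@@H]2[C@@](C)(CC1)[C@H](O[Si](C)(C)C)CC[C@]2(C)O | intermediate
14 | (1S,4R,4aR,8aR)-1,4a-dimethyl-7-(propan-2-yl)-4-[(trimethylsilyl)oxy]-1,2,3,4,4a,5,6,8a-octahydronaphthalen-1-yl prop-2-enoate | CC(C)C1=C[C@@H]2[C@@](C)(CC1)[C@H](O[Si](C)(C)C)CC[C@]2(C)OC(=O)C=C | intermediate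
15 | (1S,4R,4aR,8aR)-4-hydroxy-1,4a-dimethyl-7-(propan-2-yl)-1,2,3,4,4a,5,6,8a-octahydronaphthalen-1-yl prop-2-enoate | CC(C)C1=C[C@@H]2[C@@](C)(CC1)[C@H](O)CC[C@]2(C)OC(=O)C=C | intermediate
16 | iodobenzene | Ic1ccccc1 | starting material
17 | (1S,4R,4aR,8aR)-4-hydroxy-1,4a-dimethyl-7-(propan-2-yl)-1,2,3,4,4a,5,6,8a-octahydronaphthalen-1-yl (2E)-3-phenylprop-2-enoate | CC(C)C1=C[C@@H]2[C@@](C)(CC1)[C@H](O)CC[C@]2(C)OC(=O)/C=C/c1ccccc1 | target

**Step count**
Total: 9 steps. Longest linear sequence: 9 steps (from 1; compounds 4, 12 and 16 are bought).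

**Three steps most likely to fail**

Step 3 (the proposed new step). The risks are attack through the α′- or α-carbon, oligomerisation of the enal, and onward amine-catalysed aldol closure to a cross-conjugated dienone that would aromatise in step 4. The fallback uses known chemistry and sets out from 3 and 4. Compound 3 is converted with Me3SiOTf and Et3N in CH2Cl2 at 0 °C into the isolated exocyclic bis-silyl dienol ether trimethyl{[(4S)-4-methyl-3-methylidene-4-[(trimethylsilyl)oxy]cyclohex-1-en-1-yl]oxy}silane F1. This preformed nucleophile is added in a vinylogous Mukaiyama–Michael reaction to 4 held as its complex with the bulky Lewis acid Al(OC6H3-2,6-Ph2)3 (aluminium tris(2,6-diphenylphenoxide), toluene, −78 °C), which shields the formyl carbon so that only the β-CH2 is attacked. Aqueous work-up gives 4-{(6S)-6-methyl-3-oxo-6-[(trimethylsilyl)oxy]cyclohex-1-en-1-yl}-2-(propan-2-yl)butanal F2, and citric acid in MeOH removes the silyl group and returns to the route at 5.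

Step 4. The risks are ionisation and dehydration of the tertiary alcohol leading to a phenol, γ-enolisation and aldol closure before the methyl shift, and a slow methyl migration. The fallback sets out from 5 and replaces the protic cascade by an aprotic silyl-transfer sequence. The aldehyde is converted with HC(OMe)3 and pyridinium tosylate in MeOH into the acetal (4S)-3-[4,4-dimethoxy-3-(propan-2-yl)butyl]-4-hydroxy-4-methylcyclohex-2-en-1-one F3. Me3SiOTf (2.5 equiv) with 2,6-lutidine in CH2Cl2 at −78 → −20 °C silylates the carbinol and the enone oxygen and drives the methyl shift as a silyl-ether semipinacol (Suzuki–Tsuchihashi type). The ring silyl enol ether so formed is captured by the acetal-derived oxocarbenium ion (Noyori-type acetal aldol) to give (4aR)-8-methoxy-4a-methyl-7-(propan-2-yl)octahydronaphthalene-1,4-dione F4. DBU in CH2Cl2 then eliminates methanol and returns to the route at 8.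

Step 6. The risks are protonation from the wrong face (cis fusion), incomplete deconjugation, and reconjugation on work-up or in step 7. The fallback sets out from 9 and moves the double bond under acid through a ketal instead of a dienolate. Ethylene glycol and TsOH in benzene (Dean–Stark) form the dioxolane with migration of the alkene out of conjugation, as with steroidal 4-en-3-ones, giving (4'R,4a'R,8a'R)-4a'-methyl-7'-(propan-2-yl)-3',4',4a',5',6',8a'-hexahydro-2'H-spiro[1,3-dioxolane-2,1'-naphthalen]-4'-ol F5. Its ring fusion is checked by NOE at this stable stage. Oxalic acid on wet silica gel in CH2Cl2 at 0 °C unmasks the ketone without reconjugation and returns to the route at 10.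

**Further compounds**
F1 | step 3 | trimethyl{[(4S)-4-methyl-3-methylidene-4-[(trimethylsilyl)oxy]cyclohex-1-en-1-yl]oxy}silane | C[Si](C)(C)OC1=CC(=C)[C@@](C)(O[Si](C)(C)C)CC1
F2 | step 3 | 4-{(6S)-6-methyl-3-oxo-6-[(trimethylsilyl)oxy]cyclohex-1-en-1-yl}-2-(propan-2-yl)butanal | O=C1C=C(CCC(C(C)C)C=O)[C@@](C)(O[Si](C)(C)C)CC1
F3 | step 4 | (4S)-3-[4,4-dimethoxy-3-(propan-2-yl)butyl]-4-hydroxy-4-methylcyclohex-2-en-1-one | O=C1C=C(CCC(C(C)C)C(OC)OC)[C@@](C)(O)CC1
F4 | step 4 | (4aR)-8-methoxy-4a-methyl-7-(propan-2-yl)octahydronaphthalene-1,4-dione | CC(C)C1CC[C@@]2(C)C(=O)CCC(=O)C2C1OC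
F5 | step 6 | (4'R,4a'R,8a'R)-4a'-methyl-7'-(propan-2-yl)-3',4',4a',5',6',8a'-hexahydro-2'H-spiro[1,3-dioxolane-2,1'-naphthalen]-4'-ol | CC(C)C1=C[C@@H]2[C@@](C)(CC1)[C@H](O)CCC23OCCO3
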